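All constants are those of an exercise, and the outcome is calculated.

The ratio 7.50 of the growth constant to the initiation constant is the number of units a chain gains per chain begun while living end and initiator stand equal; both steps use free monomer, so [free monomer] cancels from it.

free monomer 0.22 M (fed, over 2.5 d); transfer agent 0.0220 M; initiator 4.4 mM; time 2.5 d; the fed solution adds 0.50 times the starting volume

    free monomer + initiator → living end + monomer in chains (k1 = 2.4 M⁻¹ h⁻¹)
    free monomer + living end → monomer in chains + living end, rate k2*[living end]*[free monomer] (k2 = 18 M⁻¹ h⁻¹)
    living end + transfer agent → dead chain (k3 = 0.58 M⁻¹ h⁻¹)
    2 living end → dead end (k4 = 130 M⁻¹ h⁻¹)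
    free monomer → uncatalysed product (k5 = 0.032 h⁻¹)

* average number of monomer units in a chain (chains begun, living or dead) at 2.5 d
* part of the free monomer that has reacted at 2.5 d

- for a step with 2 of a species take k times the square, and two of it per event
- every charge counts on the volume at the start, and the solution that is fed holds the whole dose
- the average divides the monomer in chains by the number of chains begun, living and dead together
- run time (flask): 2.5 d

*What does that ratio become in general?* Units gained per initiator used are (k2/k1)·[living end]/[initiator].

*What sets [living end]?* I balance its making, k1[initiator][free monomer], against its pairing, 2·k4[living end]². Integrating over the burning of the charged initiator gives the burn-out length B = 2(k2/k1)√(k1[free monomer]/(2·k4[initiator]₀)), the units gained per chain begun once the initiator has burnt, a kinetic chain length. Taken as amounts per starting volume, the growing volume cancels.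

*Which [free monomer]? That is the weak spot.* The feed brings 0.00367 M h⁻¹, so under this rising supply I reckon the initiator half gone after 12.6 h, by when 0.0460 M has arrived. That time is shorter than the 31.3 h lifetime of free monomer in the uncatalysed step, so I neglect that loss here.

*Is the balance fair?* At that moment [living end] is near 0.967 mM, and its pairing lifetime of 3.98 h is shorter than the initiator's half-life. Transfer, at 0.0128 h⁻¹, is slower than pairing at 0.251 h⁻¹.

*Your answers?* With that amount in the formula, the burn-out length B, the units gained per chain begun, is 4.66, so with the first unit from initiation dp is 5.66. The uncatalysed step acting on the feed by itself gives c of 55.6 %. By my dp the chains take 11.3 % of the charge, around 12.6 h, and of that a share of 21.9 % would have outlived the uncatalysed step to 2.5 d, so I add that part and commit to c of 58.0 %.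

The forecast, which differs from mine on dp, gives 6.9 and 58 %, with “the living ends, held near 1 mM or below by fast pairwise termination”.

The flask gives dp 5.95 and c 60.2 %, with 0.21 % of the initiator charge left at 2.5 d. Its units beyond the first come to 4.95, beside a burn-out length of 4.66. In the neighbour flask, charged with 0.018 M of initiator, the same feed gives a burn-out length of 2.30, hence dp 3.30. That neighbour flask gives 3.07.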